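(The earlier runs and the new flask are calculated for an exercise; noise was put on by code.)

A small charge of nucleophile, 0.520 M in beta against 0.40 M of electrophile (the limiting reagent by charge), leaves open which species leads after 2.0 h; eta has 1.00 M. An even split is the zero of the scale: above it product leads, below it electrophile leads.

the same everywhere: electrophile 0.40 M; gas 190 mM (held)

|  | nucleophile | remark | time |
|---|---|---|---|
| birch | 0.63 M | run made earlier |  |
| oak | 0.71 M | run made earlier |  |
| alder | 1.1 M | run made earlier |  |
| beta | 0.520 M |  | 2.0 h |
| eta | 1.00 M |  | 2.0 h |

| run | time / min | product / % | electrophile / % |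
|---|---|---|---|
| birch | 15.0 | 11.8 | 88.2 |
| birch | 40.0 | 23.6 | 77.6 |
| birch | 80.0 | 32.6 | 68.4 |
| birch | 120 | 38.5 | 61.5 |
| oak | 30.0 | 20.6 | 78.8 |
| oak | 60.0 | 30.3 | 68.2 |
| oak | 90.0 | 37.6 | 61.7 |
| oak | 120 | 41.5 | 57.8 |
| alder | 30.0 | 31.2 | 69.0 |
| alder | 60.0 | 44.9 | 55.4 |
| alder | 90.0 | 53.0 | 47.4 |
| alder | 120 | 58.9 | 41.1 |

(scatter of a reading: 0.5 percentage points)

* which of these there is most of at the end, counted by the electrophile in it, beta (product / electrophile)
* which of these there is most of at the end, counted by the electrophile in it, eta (product / electrophile)
* how much there is at the end of the one of these that leads, in percent of the electrophile charged: beta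
* how much there is at the end of the one of these that leads, in percent of the electrophile charged: eta

- at the start none of the gas is in solution

In the readings product and electrophile add up close to the charge, but nucleophile was not read. Two chemists therefore assume the same working rate law, k·[electrophile]·[nucleophile], and count one nucleophile used per product formed. They part over k. Let E and N be the charges, x the product fraction and u the electrophile fraction. Then θ = ln[(N − Ex)/(Nu)]/(N − E) is the time integral of k.

The first chemist holds k constant. Birch's first reading gives θ = 0.207 L mol⁻¹ at 15.0 min, which scales to 1.66 L mol⁻¹ at 120 min. Solved for x, with R = exp[(N − E)θ], the law gives x = N(R − 1)/(NR − E). So she expects product at 48.8% in beta and 74.0% in eta.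

The second chemist lets k fall with time and reads θ directly at the time wanted. At 120 min birch reads 0.895 L mol⁻¹, oak 0.909 L mol⁻¹ and alder 0.926 L mol⁻¹. Their mean is 0.910 L mol⁻¹, less than the scaled value. This mean, the second-order clock at that time, is the reckoning I commit to. It gives product 33.3% in beta, so electrophile leads there at 66.7%, and product 54.8% in eta.

The forecast, on the ground that “All three runs give nearly the same integrated value”, names electrophile at 67% in beta and product at 55% in eta.

The flask gives electrophile at 67.5% in beta, with product at 32.5% rather than 48.8%, and product at 54.9% in eta rather than 74.0%.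

    electrophile + nucleophile → acid set free + product (k = 0.0160 L mol⁻¹ min⁻¹)
    nucleophile + acid set free ⇌ protonated nucleophile, settled at all times (K = 5800 L mol⁻¹)
    acid set free + free base ⇌ salt of the base (K = 1.30 × 10⁵ L mol⁻¹, k = 1.20 L mol⁻¹ min⁻¹)
    nucleophile ⇌ dormant form (K = 1.10, k = 0.0170 min⁻¹)
    gas ⇌ free base, rate k5*(csat - [free base]) (kL = 0.0130 min⁻¹)

In eta, nucleophile and dormant form relax with a half-life of 0.356 h, while the product-forming step gives the nucleophile a half-life of 2.1 h at 0.201 h. The constant-k view has its region in the early stretch: its birch reading at 15.0 min came sooner than the length of that eta half-life. For the neighbour of eta charged with 0.24 M of electrophile, the clock gives product at 56.7%. The computed flask holds 60.4% at 2.00 h.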